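(Its constants were drawn at random within sensible limits, and the outcome is calculated.)

Time is what I ration here: larch has 8.0 min with 14 µM of enzyme, and its neighbours change the substrate.

| flask | substrate | enzyme | time |
|---|---|---|---|
| larch | 8.0 mM | 14 µM | 8.0 min |
| elm | 12 mM | 14 µM | 8.0 min |
| oak | 20 mM | 14 µM | 8.0 min |
| maple | 30 mM | 14 µM | 8.0 min |
| alder | 40 mM | 14 µM | 8.0 min |
    substrate → uncatalysed product (k1 = 3.82 × 10⁻⁵ s⁻¹)
    substrate + enzyme → target + enzyme, rate k2*[substrate]*[enzyme]/(1 + ([substrate]/Km2) + ([substrate]/Ksi2)^2) (Km2 = 14.4 mM, Ksi2 = 17.1 mM, k2 = 697 M⁻¹ s⁻¹)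
1. [target] at the end for larch, elm, oak, maple, alder, in this order
2. how the row runs (falls all the way / hardly changes / rises, then falls / rises all the way / falls, then rises)
- "hardly changes" means that all values lie within two and a half points (for a concentration: within two and a half percent of the largest)
- run time (larch): 8.0 min

One thing looks wrong at once. Alder holds 40 mM of substrate against 8.0 mM in larch, yet it starts slower, at 2.53 mM min⁻¹ against 2.64 mM min⁻¹. This is substrate inhibition: the squared term outgrows the substrate. These two starting rates therefore do not give me the row, and I need the whole path.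

Step 1 I drop, since at the start of alder the enzyme uses substrate 27.6 times as fast. Step 2 returns the enzyme, so I divide the rate law by c(substrate) and integrate. The left side is a cost, and the right side is the enzyme budget, k2 times c(enzyme) times the time, a pure number:

cost = ln(c start / c end) + (c start − c end)/Km + (c start^2 − c end^2) / (2 Ksi^2)
budget = 4.68

I guess c(substrate) at the end, correct by the cost per mM there, and go round again.

Alder: guess 20.0 mM, cost 4.13, cost per mM 0.188 mM⁻¹
next c end = 17.1 mM, cost 4.68, target 22.9 mM

Maple: guess 6.00 mM, cost 4.75, cost per mM 0.257 mM⁻¹
next c end = 6.27 mM, target 23.7 mM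

So I reckon that alder ends below maple: going from 40 mM down to 30 mM costs alder half of its budget. Oak's charge of 20 mM lies below maple's target, so I expect the row to rise, then fall.

The forecast gives 7.82 mM, 11.62 mM, 18.55 mM, 23.7 mM and 23 mM, with the shape rises, then falls, on the ground that “the squared substrate-inhibition term slows the enzyme enough”.

The flasks give 7.82 mM, 11.6 mM, 18.5 mM, 23.7 mM and 23.0 mM, so the row rises, then falls, and read from the runs it turns near 33 mM at 23.9 mM. Alder ends with 41.2% of its charge still substrate. Oak ends with 6.46% of its 20 mM charge still substrate, and that reading put into the cost line gives 4.72 against a budget of 4.68.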